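**Plan**

- **Numbering and cuts.** The oxolane ring is numbered O1, C2 (aryl, lignan C7), C3 (CH2OH, C8), C4 (arylmethyl, C8'), C5 (CH2). The hydroxymethyl carbon is traced back to a carboxyl carbon. The aryl–C7' bond is cut to an arylmagnesium reagent and a masked aldehyde. The two exocyclic bonds at C3 and C4 are cut together to dichloroketene and a 2-aryl-2,5-dihydrofuran, and the C2–aryl bond is cut to a Heck pair.
- **Enabling feature.** The carbon substituents on C3 and C4 share one face of the oxolane ring and the C2 aryl group occupies the other. A two-carbon unit can therefore be added across C3=C4 in one suprafacial event from the face the aryl group leaves open.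
- **Order of rings.** The oxolane comes ready-made from 2,3-dihydrofuran. A temporary cyclobutanone is fused on in step 5 and cut between C=O and CCl2 in step 6. The two carbons are re-tied as a temporary γ-lactone in steps 7 and 8, and this lactone is opened for good in step 9.
- **Stereochemistry.** C2 comes from the chiral P,N-ligand of the Heck arylation. C3 and C4 come from substrate-controlled, anti, suprafacial cycloaddition. The carbinol centre made in step 8 is erased in step 9.
- **Economy.** Both syringyl rings derive from one aryl bromide, used once as the triflate precursor and once as the Grignard precursor.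

Key step: step 5

Assumption: the sense of induction of the phosphinooxazoline ligand is taken from simple aryl triflates, for which the (R)-ligand is expected to give the (S)-2-aryl-2,5-dihydrofuran; if the sense proves opposite, the antipodal ligand is used.

**Step 1**
Reactants: 1 4-bromo-2,6-dimethoxyphenol
Product: 2 2-(benzyloxy)-5-bromo-1,3-dimethoxybenzene
Conditions: BnBr, K2CO3, DMF, 50 °C
Reagents that add atoms: benzyl bromide, BrCc1ccccc1
Why: Williamson ether synthesis of an acidic phenol with an SN2-active halide; benzyl is chosen because it should survive every later step and leave in the hydrogenolysis of step 9.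

**Step 2**
Reactants: 2 2-(benzyloxy)-5-bromo-1,3-dimethoxybenzene
Product: 3 4-(benzyloxy)-3,5-dimethoxyphenol
Conditions: Pd2(dba)3 (2 mol %), tBuXPhos (8 mol %), KOH (4 equiv), 1,4-dioxane–H2O, 100 °C; then dilute aq. HCl
Reagents that add atoms: potassium hydroxide, [K+].[OH-]
Why: Palladium-catalysed hydroxylation of an aryl bromide (oxidative addition to zerovalent palladium, bromide–hydroxide exchange, C–O reductive elimination driven by the bulky biaryl phosphine), with excess KOH holding the product as phenoxide so that diaryl ether formation is suppressed and the alkyl aryl ethers left untouched.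

**Step 3**
Reactants: 3 4-(benzyloxy)-3,5-dimethoxyphenol
Product: 4 4-(benzyloxy)-3,5-dimethoxyphenyl trifluoromethanesulfonate
Conditions: Tf2O, pyridine, CH2Cl2, 0 °C
Reagents that add atoms: trifluoromethanesulfonic anhydride, O=S(=O)(OS(=O)(=O)C(F)(F)F)C(F)(F)F
Why: O-sulfonylation of a phenol, which installs the weakly coordinating leaving group that the cationic Heck pathway needs.

**Step 4**
Reactants: 4 4-(benzyloxy)-3,5-dimethoxyphenyl trifluoromethanesulfonate; 5 2,3-dihydrofuran
Product: 6 (S)-2-[4-(benzyloxy)-3,5-dimethoxyphenyl]-2,5-dihydrofuran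
Conditions: Pd2(dba)3 (2.5 mol %), (R)-tBu-PHOX [(R)-4-tert-butyl-2-(2-diphenylphosphinophenyl)-4,5-dihydrooxazole] (6 mol %), iPr2NEt (2 equiv), 5 (5 equiv), THF, 60 °C
Reagents that add atoms: none
Why: Asymmetric intermolecular Heck arylation by the cationic pathway, in which the P,N-ligand selects the enol-ether face in the syn carbopalladation that puts the aryl group next to oxygen and so sets C2 as (S), syn β-hydride elimination can only run away from the arylated carbon, and phosphinooxazoline complexes release the alkene without re-insertion so that the 2,5-dihydro isomer is kept.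

**Step 5**
Reactants: 6 (S)-2-[4-(benzyloxy)-3,5-dimethoxyphenyl]-2,5-dihydrofuran; 7 trichloroacetyl chloride
Product: 9 (1R,4S,5S)-4-[4-(benzyloxy)-3,5-dimethoxyphenyl]-7,7-dichloro-3-oxabicyclo[3.2.0]heptan-6-one, via dichloroketene 8 (not isolated)
Conditions: 7 (2.5 equiv, slow addition), Zn–Cu couple, Et2O–DME, 30 °C
Reagents that add atoms: none
Why: Zinc removes two chlorines from 7 to give dichloroketene 8, whose electrophilic central carbon engages the C3=C4 π bond in a concerted, asynchronous (2+2) cycloaddition, suprafacial on the alkene and antarafacial on the ketene, with the C3–C(=O) bond running ahead of the C4–CCl2 bond. The closest known reactions are the additions of dichloroketene to cyclopentene and to unsubstituted 2,5-dihydrofuran. The four-membered ring closes by cycloaddition, both bonds forming in one kinetic step on the same alkene face, so the 3-oxabicyclo[3.2.0]heptanone can only be cis-fused. The new stereocentres C5 and C1 of the bicycle (C3 and C4 of the oxolane) are controlled by the C2 stereocentre, since the aryl group shields one face of the nearly flat ring and the ketene arrives on the other, which gives 2,3-trans and 3,4-cis. The step needs regioselectivity, and two features of 6 favour the wanted sense: the bulky CCl2 end avoids the alkene carbon flanked by the aryl-bearing C2 while the slim sp carbon can bond there, and the positive charge that builds on the second alkene carbon is better placed at C4, farther from the inductively withdrawing aryl-substituted C2. Chemoselectivity over acylation or Lewis-acid ionisation of the allylic, benzylic ether oxygen is helped by DME, which ties up ZnCl2, by slow addition of 7, and by the flanked, twisted 4-benzyloxy group, which makes the aryl ring only a modest cation stabiliser.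

**Step 6**
Reactants: 9 (1R,4S,5S)-4-[4-(benzyloxy)-3,5-dimethoxyphenyl]-7,7-dichloro-3-oxabicyclo[3.2.0]heptan-6-one
Product: 10 (2S,3S,4R)-2-[4-(benzyloxy)-3,5-dimethoxyphenyl]-4-(dichloromethyl)oxolane-3-carboxylic acid
Conditions: LiOH (1.5 equiv), THF–H2O, 0 °C; then cold dilute aq. HCl to pH 3
Reagents that add atoms: lithium hydroxide, [Li+].[OH-]
Why: Haloform-type cleavage in which hydroxide adds to the strained, chlorine-activated carbonyl and the tetrahedral intermediate expels the dichloromethyl carbanion, which water protonates; no ring stereocentre is touched and the resulting carboxylate is not enolisable under these conditions, so the 3,4-cis relation should hold.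

**Step 7**
Reactants: 10 (2S,3S,4R)-2-[4-(benzyloxy)-3,5-dimethoxyphenyl]-4-(dichloromethyl)oxolane-3-carboxylic acid
Product: 12 (3aR,6S,6aS)-6-[4-(benzyloxy)-3,5-dimethoxyphenyl]-3-hydroxytetrahydro-1H,3H-furo[3,4-c]furan-1-one (cis-fused pseudo-acid; epimers at lactol carbon C3), via chlorolactone 11 (not isolated)
Conditions: AgOAc (2.2 equiv), acetone–H2O (4:1), 45 °C, dark
Reagents that add atoms: water, O
Why: Silver-assisted hydrolysis of a gem-dichloride with neighbouring-group participation, in which the cis carboxylate displaces the first chloride in a 5-exo-tet lactonisation to 11 and water captures the acyloxy-stabilised cation left by the second chloride, while the acetate buffer stays too weakly acidic to ionise the benzylic C2–O bond and the closed lactol masks the epimerisable aldehyde.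

**Step 8**
Reactants: 12 (3aR,6S,6aS)-6-[4-(benzyloxy)-3,5-dimethoxyphenyl]-3-hydroxytetrahydro-1H,3H-furo[3,4-c]furan-1-one; 2 2-(benzyloxy)-5-bromo-1,3-dimethoxybenzene
Product: 15 (3aR,6S,6aS)-3,6-bis[4-(benzyloxy)-3,5-dimethoxyphenyl]tetrahydro-1H,3H-furo[3,4-c]furan-1-one (epimers at C3), via arylmagnesium bromide 13 (not isolated), via hydroxy acid 14 (not isolated)
Conditions: 2 (2.5 equiv), Mg, THF, 40 °C; then 12, THF, −40 to 0 °C; cold dilute aq. HCl, then rt
Reagents that add atoms: none
Why: Grignard addition to the open aldehyde form of a pseudo-acid (the reaction type that turns 3-hydroxyphthalide into 3-arylphthalides), where the first equivalent deprotonates, the second adds to the aldehyde faster than it enolises it at low temperature, the carboxylate is inert, the cis γ-hydroxy acid 14 lactonises on acidification, and the new carbinol centre needs no control because step 9 removes it.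

**Step 9**
Reactants: 15 (3aR,6S,6aS)-3,6-bis[4-(benzyloxy)-3,5-dimethoxyphenyl]tetrahydro-1H,3H-furo[3,4-c]furan-1-one
Product: 16 (2S,3S,4R)-4-(4-hydroxy-3,5-dimethoxybenzyl)-2-(4-hydroxy-3,5-dimethoxyphenyl)oxolane-3-carboxylic acid
Conditions: H2 (1–3 atm), 10% Pd/C, EtOAc–EtOH, rt, stopped after uptake of 3 equiv H2
Reagents that add atoms: none
Why: Catalytic hydrogenolysis of the two O-benzyl ethers and of the benzylic acyloxy C–O bond of the lactone; carboxylate is a much better leaving group than the ring alkoxide and its departure relieves the bicyclic strain, so the C2–O bond of the oxolane should survive monitored uptake, and C2, C3 and C4 are not touched.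

**Step 10**
Reactants: 16 (2S,3S,4R)-4-(4-hydroxy-3,5-dimethoxybenzyl)-2-(4-hydroxy-3,5-dimethoxyphenyl)oxolane-3-carboxylic acid
Product: 17 (+)-(7S,8R,8'R)-5,5'-dimethoxylariciresinol
Conditions: BH3·THF (5 equiv), THF, 0 °C to rt; MeOH, then aqueous work-up
Reagents that add atoms: none
Why: Chemoselective borane reduction of a carboxylic acid through its acyloxyborane; the phenols only take up borane as aryl borates that the quench releases, the ethers are inert, and nothing is enolised under these non-basic conditions.

**Compound list**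

1 | 4-bromo-2,6-dimethoxyphenol | COc1cc(Br)cc(OC)c1O | starting material
2 | 2-(benzyloxy)-5-bromo-1,3-dimethoxybenzene | COc1cc(Br)cc(OC)c1OCc1ccccc1 | intermediate
3 | 4-(benzyloxy)-3,5-dimethoxyphenol | COc1cc(O)cc(OC)c1OCc1ccccc1 | intermediate
4 | 4-(benzyloxy)-3,5-dimethoxyphenyl trifluoromethanesulfonate | COc1cc(OS(=O)(=O)C(F)(F)F)cc(OC)c1OCc1ccccc1 | intermediate
5 | 2,3-dihydrofuran | C1=COCC1 | starting material
6 | (S)-2-[4-(benzyloxy)-3,5-dimethoxyphenyl]-2,5-dihydrofuran | COc1cc([C@H]2OCC=C2)cc(OC)c1OCc1ccccc1 | intermediate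
7 | trichloroacetyl chloride | ClC(Cl)(Cl)C(Cl)=O | starting material
8 | dichloroketene | ClC(Cl)=C=O | intermediate (not isolated)
9 | (1R,4S,5S)-4-[4-(benzyloxy)-3,5-dimethoxyphenyl]-7,7-dichloro-3-oxabicyclo[3.2.0]heptan-6-one | COc1cc([C@H]2OC[C@H]3[C@@H]2C(=O)C3(Cl)Cl)cc(OC)c1OCc1ccccc1 | intermediate
10 | (2S,3S,4R)-2-[4-(benzyloxy)-3,5-dimethoxyphenyl]-4-(dichloromethyl)oxolane-3-carboxylic acid | COc1cc([C@H]2OC[C@H](C(Cl)Cl)[C@@H]2C(=O)O)cc(OC)c1OCc1ccccc1 | intermediate
11 | (3aR,6S,6aS)-6-[4-(benzyloxy)-3,5-dimethoxyphenyl]-3-chlorotetrahydro-1H,3H-furo[3,4-c]furan-1-one (C3 undefined) | COc1cc([C@H]2OC[C@H]3[C@@H]2C(=O)OC3Cl)cc(OC)c1OCc1ccccc1 | intermediate (not isolated)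
12 | (3aR,6S,6aS)-6-[4-(benzyloxy)-3,5-dimethoxyphenyl]-3-hydroxytetrahydro-1H,3H-furo[3,4-c]furan-1-one (lactol epimers at C3) | COc1cc([C@H]2OC[C@H]3[C@@H]2C(=O)OC3O)cc(OC)c1OCc1ccccc1 | intermediate
13 | [4-(benzyloxy)-3,5-dimethoxyphenyl]magnesium bromide | COc1cc([Mg]Br)cc(OC)c1OCc1ccccc1 | intermediate (not isolated)
14 | (2S,3S,4R)-2-[4-(benzyloxy)-3,5-dimethoxyphenyl]-4-{[4-(benzyloxy)-3,5-dimethoxyphenyl](hydroxy)methyl}oxolane-3-carboxylic acid (carbinol epimers) | COc1cc([C@H]2OC[C@H](C(O)c3cc(OC)c(OCc4ccccc4)c(OC)c3)[C@@H]2C(=O)O)cc(OC)c1OCc1ccccc1 | intermediate (not isolated)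
15 | (3aR,6S,6aS)-3,6-bis[4-(benzyloxy)-3,5-dimethoxyphenyl]tetrahydro-1H,3H-furo[3,4-c]furan-1-one (epimers at C3) | COc1cc([C@H]2OC[C@H]3[C@@H]2C(=O)OC3c4cc(OC)c(OCc5ccccc5)c(OC)c4)cc(OC)c1OCc1ccccc1 | intermediate
16 | (2S,3S,4R)-4-(4-hydroxy-3,5-dimethoxybenzyl)-2-(4-hydroxy-3,5-dimethoxyphenyl)oxolane-3-carboxylic acid | COc1cc([C@H]2OC[C@H](Cc3cc(OC)c(O)c(OC)c3)[C@@H]2C(=O)O)cc(OC)c1O | intermediate
17 | (+)-(7S,8R,8'R)-5,5'-dimethoxylariciresinol | COc1cc(C[C@H]2CO[C@H](c3cc(OC)c(O)c(OC)c3)[C@H]2CO)cc(OC)c1O | target

**Step count**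

Total step count: 10. Longest linear sequence: 10 steps (1 to 17). Compound 2 enters twice, in steps 2 and 8.

**Steps most likely to fail**

**Step 5.** The ketene may add in the reverse orientation, or without useful preference, because only the remote C2 substituent distinguishes the two alkene carbons.

The fallback sets out from 6 and returns at 17. It accepts the reverse orientation and exchanges the roles of the two new carbons: the carbonyl carbon becomes the benzylic carbon and the CCl2 carbon becomes the hydroxymethyl carbon. The cycloaddition on 6 then supplies, after separation where both isomers form, the regioisomeric cycloadduct F1. LiOH cleavage as in step 6 should give the transposed dichloromethyl acid F2, and AgOAc in aqueous acetone should give the transposed pseudo-acid F3. NaBH4 reduces the aldehyde form of F3, and acidification closes the cis-fused lactone F4. Bromine–lithium exchange on 2 (nBuLi, THF, −78 °C) gives the aryllithium F5. One equivalent of F5 is acylated by F4 at −78 °C to give the hydroxy ketone F6, which should rest as its cis-fused hemiketal and so protect the α-centre. Hydrogenation over Pd/C in EtOH with a little AcOH takes the aryl ketone down to the methylene group and removes both benzyl groups, giving 17.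

**Step 7.** The unactivated gem-dichloride may resist displacement even with silver assistance. It may also lose HCl to a chloroalkene, or the freed aldehyde may epimerise at C4 before it closes.

The fallback sets out from 9 and returns at 12, replacing steps 6 and 7. It cleaves the C6–C7 bond oxidatively instead of by expulsion of a carbanion. Zn in AcOH removes both chlorines to give the dechlorinated cyclobutanone F7. LDA and then Me3SiCl at −78 °C deprotonate only the CH2 side, since a bridgehead enolate is too strained, and give the silyl enol ether F8. Ozonolysis with one equivalent of ozone (CH2Cl2–MeOH, −78 °C, then Me2S) cuts the enol double bond to an aldehyde and a silyl ester. The silyl ester hydrolyses on work-up and closes to 12.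

**Step 9.** Hydrogenolysis may run on into the ring C2–O bond, or it may stall at the debenzylated lactone.

The fallback sets out from 12 and 1 and returns at 16. It removes the lactone C–O bond by a quinone-methide reduction that only the ring on C7' can undergo. Silylation of 1 (TBSCl, imidazole, DMF) gives the silyl-protected aryl bromide F9, and Mg in THF gives the silyl-protected Grignard reagent F10. Addition of F10 to 12 as in step 8 gives the mixed-protected lactone F11. TBAF with NaBH4 in THF–EtOH frees the phenoxide, which expels the carboxylate by 1,6-elimination. Borohydride then reduces the p-quinone methide at the benzylic carbon to the mono-benzyl acid F12. The benzyl-capped ring on C2 cannot form a quinone methide, so its C–O bond stays intact. A brief hydrogenolysis (H2, Pd/C, EtOAc) of the single aryl benzyl ether, which is much faster than ring opening, gives 16.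

**Further compounds**

F1 | step 5 | (1S,2S,5R)-2-[4-(benzyloxy)-3,5-dimethoxyphenyl]-7,7-dichloro-3-oxabicyclo[3.2.0]heptan-6-one (regioisomeric cycloadduct) | COc1cc([C@H]2OC[C@H]3[C@@H]2C(Cl)(Cl)C3=O)cc(OC)c1OCc1ccccc1
F2 | step 5 | (3R,4S,5S)-5-[4-(benzyloxy)-3,5-dimethoxyphenyl]-4-(dichloromethyl)oxolane-3-carboxylic acid (transposed dichloromethyl acid) | COc1cc([C@H]2OC[C@H](C(=O)O)[C@@H]2C(Cl)Cl)cc(OC)c1OCc1ccccc1
F3 | step 5 | (3aS,4S,6aR)-4-[4-(benzyloxy)-3,5-dimethoxyphenyl]-3-hydroxytetrahydro-1H,3H-furo[3,4-c]furan-1-one (transposed pseudo-acid, lactol epimers) | COc1cc([C@H]2OC[C@H]3[C@@H]2C(O)OC3=O)cc(OC)c1OCc1ccccc1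
F4 | step 5 | (3aR,4S,6aR)-4-[4-(benzyloxy)-3,5-dimethoxyphenyl]tetrahydro-1H,3H-furo[3,4-c]furan-1-one (cis-fused lactone) | COc1cc([C@H]2OC[C@H]3[C@@H]2COC3=O)cc(OC)c1OCc1ccccc1
F5 | step 5 | [4-(benzyloxy)-3,5-dimethoxyphenyl]lithium (aryllithium) | [Li]c1cc(OC)c(OCc2ccccc2)c(OC)c1
F6 | step 5 | [4-(benzyloxy)-3,5-dimethoxyphenyl]{(3R,4R,5S)-5-[4-(benzyloxy)-3,5-dimethoxyphenyl]-4-(hydroxymethyl)oxolan-3-yl}methanone (hydroxy ketone) | COc1cc([C@H]2OC[C@H](C(=O)c3cc(OC)c(OCc4ccccc4)c(OC)c3)[C@@H]2CO)cc(OC)c1OCc1ccccc1
F7 | step 7 | (1R,4S,5S)-4-[4-(benzyloxy)-3,5-dimethoxyphenyl]-3-oxabicyclo[3.2.0]heptan-6-one (dechlorinated cyclobutanone) | COc1cc([C@H]2OC[C@H]3[C@@H]2C(=O)C3)cc(OC)c1OCc1ccccc1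
F8 | step 7 | {[(1R,4S,5S)-4-[4-(benzyloxy)-3,5-dimethoxyphenyl]-3-oxabicyclo[3.2.0]hept-6-en-6-yl]oxy}trimethylsilane (silyl enol ether) | COc1cc([C@H]2OC[C@H]3[C@@H]2C(O[Si](C)(C)C)=C3)cc(OC)c1OCc1ccccc1
F9 | step 9 | (4-bromo-2,6-dimethoxyphenoxy)(tert-butyl)dimethylsilane (silyl-protected aryl bromide) | COc1cc(Br)cc(OC)c1O[Si](C)(C)C(C)(C)C
F10 | step 9 | {4-[(tert-butyldimethylsilyl)oxy]-3,5-dimethoxyphenyl}magnesium bromide (silyl-protected Grignard reagent) | COc1cc([Mg]Br)cc(OC)c1O[Si](C)(C)C(C)(C)C
F11 | step 9 | (3aR,6S,6aS)-6-[4-(benzyloxy)-3,5-dimethoxyphenyl]-3-{4-[(tert-butyldimethylsilyl)oxy]-3,5-dimethoxyphenyl}tetrahydro-1H,3H-furo[3,4-c]furan-1-one (mixed-protected lactone, epimers at C3) | COc1cc([C@H]2OC[C@H]3[C@@H]2C(=O)OC3c4cc(OC)c(O[Si](C)(C)C(C)(C)C)c(OC)c4)cc(OC)c1OCc1ccccc1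
F12 | step 9 | (2S,3S,4R)-2-[4-(benzyloxy)-3,5-dimethoxyphenyl]-4-(4-hydroxy-3,5-dimethoxybenzyl)oxolane-3-carboxylic acid (mono-benzyl acid) | COc1cc([C@H]2OC[C@H](Cc3cc(OC)c(O)c(OC)c3)[C@@H]2C(=O)O)cc(OC)c1OCc1ccccc1
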